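**Retrosynthetic overview**
1. Target ⇒ meso cyclobutane-1,3-diacid (aryl groups cis; one CO2H cis to both, one trans) + 2 × 5,6-dihydropyridin-2(1H)-one, by double N-acylation; both lactam rings are bought intact.
2. Cyclobutane diacid ⇒ 2-exo,4-endo 1,3-diarylbicyclo[1.1.0]butane-2,4-dibenzyl ester: syn hydrogenolysis of the central bond makes the aryl groups cis and unmasks the four-membered ring; the benzyl esters are cleaved in the same pot.
3. exo,endo diester ⇒ exo,exo diester by a single wing epimerisation.
4. Bicyclobutane ⇒ bis(3,4-dimethoxyphenyl)acetylene + 2 benzyl diazoacetate: double carbene transfer, both three-membered rings closed in one operation (key step).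
5. Ring order: arenes and lactams purchased; cyclopropene ring → second three-membered ring (same pot) → cyclobutane by central-bond cleavage; the alkyne comes from 4-iodoveratrole and trimethylsilylacetylene.

Assumption: the target has a mirror plane through the two carbonyl-bearing ring carbons, so it is an achiral meso compound; the stereodescriptors define one relative configuration (aryl groups cis, one acyl group cis to both, the other trans) and no absolute stereocontrol is needed.

**Route**

Step 1
Reactants: 1 4-iodoveratrole (4-iodo-1,2-dimethoxybenzene, 2.05 equiv); 2 trimethylsilylacetylene (1 equiv)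
Product: 5 bis(3,4-dimethoxyphenyl)acetylene, via silylalkyne 3 (not isolated), via terminal alkyne 4 (not isolated)
Conditions: PdCl2(PPh3)2 (6 mol %), CuI (10 mol %), DBU (6 equiv), H2O (1 equiv), MeCN, 60 °C, 18 h
Reagents that add atoms: none
Why: One-pot Sonogashira coupling, in situ DBU/water desilylation and second Sonogashira coupling give the symmetrical diarylalkyne from a readily activated aryl iodide, and no stereocentre is formed.

Step 2
Reactants: 5 bis(3,4-dimethoxyphenyl)acetylene; 6 benzyl diazoacetate (4 equiv, syringe pump over 16 h)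
Product: 8 dibenzyl 2-exo,4-exo-1,3-bis(3,4-dimethoxyphenyl)bicyclo[1.1.0]butane-2,4-dicarboxylate, via cyclopropene ester 7 (not isolated)
Conditions: Rh2(OAc)4 (2 mol %), CH2Cl2, 40 °C
Reagents that add atoms: none
Why: Two consecutive metal-carbenoid [2+1] transfers (cyclopropenation of the electron-rich alkyne, then cyclopropanation of the strained cyclopropene C=C) close both three-membered rings in one operation, and because the second carbenoid attacks the face anti to the C3 ester and turns its own ester towards the open aryl side rather than over the ring C–H, both wing esters come out exo (meso 8).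

Step 3
Reactants: 8 dibenzyl 2-exo,4-exo-1,3-bis(3,4-dimethoxyphenyl)bicyclo[1.1.0]butane-2,4-dicarboxylate
Product: 9 dibenzyl 2-exo,4-endo-1,3-bis(3,4-dimethoxyphenyl)bicyclo[1.1.0]butane-2,4-dicarboxylate
Conditions: BnONa (0.3 equiv, 1.0 M in BnOH), THF, 25 °C, HPLC control, AcOH quench at maximum of 9; chromatography, recovered 8 recycled
Reagents that add atoms: none
Why: Base-catalysed epimerisation through the wing ester enolate (degenerate alkoxide, so no transesterification) moves one ester out of the exo site, where it is squeezed between the ortho hydrogens of both bridgehead aryl rings, into the endo site, and since the second ester reacts more slowly (its endo hydrogen is then screened by the new endo ester) stopping at partial conversion gives the exo,endo isomer with one ester on each face of the future cyclobutane.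

Step 4
Reactants: 9 dibenzyl 2-exo,4-endo-1,3-bis(3,4-dimethoxyphenyl)bicyclo[1.1.0]butane-2,4-dicarboxylate
Product: 11 r-1,c-2,t-3,c-4-2,4-bis(3,4-dimethoxyphenyl)cyclobutane-1,3-dicarboxylic acid, via dibenzyl cyclobutane diester 10 (not isolated)
Conditions: H2 (1 atm), 10% Pd/C, THF, 25 °C
Reagents that add atoms: none
Why: Catalytic hydrogenolysis of the strained, doubly benzylic central σ-bond delivers both hydrogens from the metal surface to the exposed convex face (syn addition), so the two aryl groups end up cis, on the face of the former endo ester and opposite the former exo ester, while the same conditions cleave the benzyl esters (O-debenzylation) without a basic hydrolysis that could epimerise the crowded cis carboxyl.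

Step 5
Reactants: 11 r-1,c-2,t-3,c-4-2,4-bis(3,4-dimethoxyphenyl)cyclobutane-1,3-dicarboxylic acid; 12 5,6-dihydropyridin-2(1H)-one (2.1 equiv)
Product: 15 1,1'-{[r-1,c-2,t-3,c-4-2,4-bis(3,4-dimethoxyphenyl)cyclobutane-1,3-diyl]dicarbonyl}bis(5,6-dihydropyridin-2(1H)-one), via bis(acid chloride) 13 (not isolated), via lithium lactamate 14 (not isolated)
Conditions: (COCl)2 (2.5 equiv), DMF (cat.), CH2Cl2, 0 → 25 °C, evaporate; then added to 12/LiN(SiMe3)2 (2.0 equiv) in THF, −78 → −40 °C; NH4Cl quench
Reagents that add atoms: none
Why: Acid chloride formation followed by N-acylation of the preformed lithium lactamate (imide formation) attaches both lactam rings at low temperature with no excess base, and the ring stereocentres stay untouched because α-deprotonation on a cyclobutane (exocyclic enolate on a four-membered ring) is slow under these conditions.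

**Compound list**
1 | 4-iodoveratrole (4-iodo-1,2-dimethoxybenzene) | COc1ccc(I)cc1OC | starting material
2 | trimethylsilylacetylene (ethynyltrimethylsilane) | C#C[Si](C)(C)C | starting material
3 | [(3,4-dimethoxyphenyl)ethynyl]trimethylsilane | COc1ccc(C#C[Si](C)(C)C)cc1OC | intermediate
4 | 4-ethynyl-1,2-dimethoxybenzene | COc1ccc(C#C)cc1OC | intermediate
5 | bis(3,4-dimethoxyphenyl)acetylene | COc1ccc(C#Cc2ccc(OC)c(OC)c2)cc1OC | intermediate
6 | benzyl diazoacetate | [N-]=[N+]=CC(=O)OCc1ccccc1 | starting material
7 | benzyl 2,3-bis(3,4-dimethoxyphenyl)cycloprop-2-ene-1-carboxylate | COc1ccc(C2=C(c3ccc(OC)c(OC)c3)C2C(=O)OCc4ccccc4)cc1OC | intermediate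
8 | dibenzyl 2-exo,4-exo-1,3-bis(3,4-dimethoxyphenyl)bicyclo[1.1.0]butane-2,4-dicarboxylate (meso; both esters cis to the bridgehead aryl groups) | COc1ccc([C@@]23[C@@H](C(=O)OCc4ccccc4)[C@]2(c5ccc(OC)c(OC)c5)[C@H]3C(=O)OCc6ccccc6)cc1OC | intermediate
9 | dibenzyl 2-exo,4-endo-1,3-bis(3,4-dimethoxyphenyl)bicyclo[1.1.0]butane-2,4-dicarboxylate (achiral; one ester exo, one endo) | COc1ccc([C@@]23[C@@H](C(=O)OCc4ccccc4)[C@]2(c5ccc(OC)c(OC)c5)[C@@H]3C(=O)OCc6ccccc6)cc1OC | intermediate
10 | dibenzyl r-1,c-2,t-3,c-4-2,4-bis(3,4-dimethoxyphenyl)cyclobutane-1,3-dicarboxylate (aryl groups cis; C1 ester cis to both, C3 ester trans) | COc1ccc([C@H]2[C@H](C(=O)OCc3ccccc3)[C@@H](c4ccc(OC)c(OC)c4)[C@H]2C(=O)OCc5ccccc5)cc1OC | intermediate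
11 | r-1,c-2,t-3,c-4-2,4-bis(3,4-dimethoxyphenyl)cyclobutane-1,3-dicarboxylic acid (meso) | COc1ccc([C@H]2[C@H](C(=O)O)[C@@H](c3ccc(OC)c(OC)c3)[C@H]2C(=O)O)cc1OC | intermediate
12 | 5,6-dihydropyridin-2(1H)-one | O=C1C=CCCN1 | starting material
13 | r-1,c-2,t-3,c-4-2,4-bis(3,4-dimethoxyphenyl)cyclobutane-1,3-dicarbonyl dichloride | COc1ccc([C@H]2[C@H](C(=O)Cl)[C@@H](c3ccc(OC)c(OC)c3)[C@H]2C(=O)Cl)cc1OC | intermediate
14 | lithium salt of 5,6-dihydropyridin-2(1H)-one (N-lithio lactam) | [Li]N1CCC=CC1=O | intermediate
15 | 1,1'-{[r-1,c-2,t-3,c-4-2,4-bis(3,4-dimethoxyphenyl)cyclobutane-1,3-diyl]dicarbonyl}bis(5,6-dihydropyridin-2(1H)-one) (meso) | COc1ccc([C@H]2[C@H](C(=O)N3CCC=CC3=O)[C@@H](c3ccc(OC)c(OC)c3)[C@H]2C(=O)N2CCC=CC2=O)cc1OC | target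

**Totals**
Total step count: 5. Longest linear sequence: 5 steps (1 → 5 → 8 → 9 → 11 → 15).

**Steps most likely to fail, with fallbacks**

Step 2. The second carbenoid transfer onto the hindered, tetrasubstituted cyclopropene 7 can lose out to carbene dimerisation, to attack on the dimethoxyaryl rings or to metal-induced ring opening of 7. The fallback leaves the bicyclobutane logic and puts the aryl groups onto a preformed four-membered ring by directed C–H arylation; it sets out from 1 and comes back at 11. Commercial trans-3-(methoxycarbonyl)cyclobutane-1-carboxylic acid is coupled with 2-(methylsulfanyl)aniline (EDC·HCl, DMAP, CH2Cl2) to give methyl trans-3-{[2-(methylsulfanyl)phenyl]carbamoyl}cyclobutane-1-carboxylate F1. Twofold β-C–H arylation with 1 (Pd(OAc)2, Ag2CO3, PivOH, (CF3)2CHOH, 90 °C) places both aryl groups cis to the directing amide and therefore trans to the ester, giving methyl 2,4-bis(3,4-dimethoxyphenyl)-3-{[2-(methylsulfanyl)phenyl]carbamoyl}cyclobutane-1-carboxylate F2. Boc2O and DMAP in MeCN convert it into methyl 3-{(tert-butoxycarbonyl)[2-(methylsulfanyl)phenyl]carbamoyl}-2,4-bis(3,4-dimethoxyphenyl)cyclobutane-1-carboxylate F3. LiOH and H2O2 (THF–H2O, 0 °C) then cleave the activated amide and the methyl ester under conditions too mild to epimerise the cis centre, giving 11.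

Step 3. A clean stop after one epimerisation is not assured; an over-run gives the endo,endo diester, which is lost material. The fallback sets the crowded cis carboxyl by decarboxylative protonation instead of epimerisation; it sets out from 7 (isolated by stopping step 2 after 1.2 equiv of 6) and comes back at 11. Compound 7 and dibenzyl diazomalonate (Rh2(OAc)4, ClCH2CH2Cl, 80 °C) give tribenzyl 4-exo-1,3-bis(3,4-dimethoxyphenyl)bicyclo[1.1.0]butane-2,2,4-tricarboxylate F4; the carbenoid adds anti to the ester of 7 and the new geminal wing raises no exo or endo question. H2 and Pd/C as in step 4 give r-2,t-3,c-4-2,4-bis(3,4-dimethoxyphenyl)cyclobutane-1,1,3-tricarboxylic acid F5. Heating F5 (1,4-dioxane, 100 °C) decarboxylates the malonic acid, and the enol is protonated on the face away from the two cis aryl groups, which leaves the remaining C1 carboxyl cis to them, that is 11.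

Step 4. The catalyst may also cut a side bond of the bicyclobutane or deliver hydrogen non-syn, and the liberated acid may open the strained ring before reduction. The fallback is an ionic instead of a surface hydrogenation; it sets out from 9 and comes back at 11. CF3CO2H and Et3SiH (CH2Cl2, −78 → 0 °C) protonate the central bond to an aryl-stabilised cyclobutyl cation, which takes hydride on the face away from the transannular aryl group; this again gives cis aryl groups, now with the benzyl esters intact as isolated 10. A separate debenzylation (H2, 10% Pd/C, THF) then gives 11. No compound outside the compound list is made (F0).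

**Further compounds**
F1 | step 2 | methyl trans-3-{[2-(methylsulfanyl)phenyl]carbamoyl}cyclobutane-1-carboxylate | COC(=O)[C@H]1C[C@H](C(=O)Nc2ccccc2SC)C1
F2 | step 2 | methyl 2,4-bis(3,4-dimethoxyphenyl)-3-{[2-(methylsulfanyl)phenyl]carbamoyl}cyclobutane-1-carboxylate (aryl groups and amide on one face, ester on the other) | COc1ccc([C@H]2[C@H](C(=O)OC)[C@@H](c3ccc(OC)c(OC)c3)[C@H]2C(=O)Nc4ccccc4SC)cc1OC
F3 | step 2 | methyl 3-{(tert-butoxycarbonyl)[2-(methylsulfanyl)phenyl]carbamoyl}-2,4-bis(3,4-dimethoxyphenyl)cyclobutane-1-carboxylate (same relative configuration as F2) | COc1ccc([C@H]2[C@H](C(=O)OC)[C@@H](c3ccc(OC)c(OC)c3)[C@H]2C(=O)N(C(=O)OC(C)(C)C)c4ccccc4SC)cc1OC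
F4 | step 3 | tribenzyl 4-exo-1,3-bis(3,4-dimethoxyphenyl)bicyclo[1.1.0]butane-2,2,4-tricarboxylate | COc1ccc([C@@]23[C@@H](C(=O)OCc4ccccc4)[C@]2(c5ccc(OC)c(OC)c5)C3(C(=O)OCc6ccccc6)C(=O)OCc7ccccc7)cc1OC
F5 | step 3 | r-2,t-3,c-4-2,4-bis(3,4-dimethoxyphenyl)cyclobutane-1,1,3-tricarboxylic acid (aryl groups cis, C3 carboxyl trans to both) | COc1ccc([C@H]2[C@H](C(=O)O)[C@@H](c3ccc(OC)c(OC)c3)C2(C(=O)O)C(=O)O)cc1OC
F0 | step 4 | none | none
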